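The reading at 6.0 h comes twice as late as the end of the feed, so I asked what the flask holds once G is in.

| setting | Friday's | flask |
|---|---|---|
| Z | 0.025 M | 0.050 M |
| G | 1.3 equiv (fed, over 3.0 h) | 1.30 equiv (fed, over 3.0 h) |
| remark | run made earlier; the fed solution adds 0.10 times the starting volume | the fed solution adds 0.10 times the starting volume |
| time |  | 6.0 h |

- Friday's (time / min: X / %, Q / %, Z / %): 6.00: 0, 4.2, 95.8; 12.0: 0, 8.3, 93.6; 30.0: 1.6, 15.6, 83.9; 80.0: 2.1, 31.4, 65.6

(readings scatter by 1 percentage point)

- amounts are per litre of the starting volume; all of the dose is in the solution fed
- steps under discussion: Z <-> Q; X <-> J; G + Q <-> X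
- the reaction counts as stopped when no species that holds the Z changes by six tenths of a point or more over the second half of the time

- why nothing more happens at 6.0 h, or that something still does (it is still moving / forward and back rates have come level / G has run out first / all of Z has reacted)
- amount of X at 6.0 h, in percent of the Z charged
- amount of Q at 6.0 h, in percent of the Z charged
- amount of X if the flask were left three thousand times as long, in percent of the Z charged

My bench rule was the pseudo-first-order habit for a reagent in excess: let G turn Q into X and count no way back. I tested it with Γ, the ratio X/Q divided by the G concentration. Γ loses time only if G + Q to X has come level, and it is then the ratio of the rate constants of that step. G was taken as fed, and the X it had used was ignored. If the step runs forward while Q and G both rise with time, X/Q goes with the square of time and Γ with time itself. On Friday's run Γ should then have grown 2.67-fold from 30.0 min to 80.0 min.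

The readings gave 19.3 M⁻¹ and then 4.84 M⁻¹. These are loose: the X readings of 1.6% and 2.1% stand against a scatter of 1 percentage point, so the fall in Γ lies within the scatter and does not test the rule. The border of my rule, where a way back would stop Γ rising, lay beyond what these readings could show. As a rough guess of my own, I assumed the step level by the reading and held Γ at the later value. With G at its full 0.0591 M, my reckoning gave X/Q near 0.286, with Q above X.

The forecast differed: it is still moving, X 55%, Q 20%, and X 90% in the long run, on the ground that “Excess G pulls everything toward X”.

The flask gave this answer on its state at the reading: it is still moving. It held X 18.6% and Q 37.9%, and X reached 19.8% after the long wait asked about.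

    Z ⇌ Q (K = 1.30, k = 0.00640 min⁻¹)
    X ⇌ J (K = 0.520, k = 0.0140 min⁻¹)
    G + Q ⇌ X (K = 11.0 M⁻¹, k = 0.260 M⁻¹ min⁻¹)

At 6.00 h the forward half-life of Q by G + Q to X was 0.96 h, short against the 6.0 h of the run, yet the backward turnover of that step was 77% of the forward one. With G at 78.5% of its own charge, Γ in the flask stood at 10.6 M⁻¹, beside the 4.84 M⁻¹ read on Friday's run and a K3 of 11 M⁻¹. The same recipe at 0.12 M of Z held G at 66.8% of its charge, X at 28.7% and Q at 28.6%, which gives Γ = 10.6 M⁻¹.

The data stem from a simulated flask with made-up constants, and the scatter is random.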